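**Plan**

Ring labels: A = the 3,5-dihydroxyphenoxy ring, B = the middle ring that carries both ether oxygens, C = the hexasubstituted ring, D and E = the two 2,4,6-trihydroxyphenyl rings.
Cuts, in retrosynthetic order: first the two biaryl bonds C3(ring C)–C1(ring D) and C5(ring C)–C1(ring E) together; then the aryl–oxygen bond of the A–B ether on the ring A side; last the aryl–oxygen bond of the B–C ether on the ring B side.
Enabling feature: on ring C the aryl-bearing carbons C3 and C5 are the two ortho positions of the C4 oxygen and carry identical rings D and E. A precursor in which O4 of ring C is the only free hydroxyl can therefore receive both aryl groups in one two-directional, phenol-directed operation.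
Forward order: all five benzene rings are purchased. Ring C is joined to ring B by fluoride displacement next to an aldehyde, the aldehyde is turned into a hydroxyl, ring A is attached there by copper catalysis, the ring C hydroxyl is unmasked, rings D and E are attached together from an aryllead triacetate, and all methyl ethers are cleaved at the end.
Stereochemistry: the target has no stereocentre, and the two biaryl axes are not stereogenic because rings D and E are symmetric about them, so nothing needs to be controlled.

Key step: step 9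

Remark on the chemistry: the free polyphenol is assumed to be isolable when air is excluded during work-up.

**Route**

Step 1
Reactants: 1 2,6-dimethoxy-1,4-benzoquinone
Product: 2 2,6-dimethoxybenzene-1,4-diol
Conditions: Na2S2O4, H2O/EtOAc, rt, argon
Reagents that add atoms: none
Why: Dithionite reduction of a para-quinone to its hydroquinone is a fast two-electron reduction that leaves both methyl ethers untouched, and the air-sensitive diol is carried on under argon.

Step 2
Reactants: 2 2,6-dimethoxybenzene-1,4-diol
Product: 3 4-(benzyloxy)-2,6-dimethoxyphenol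
Conditions: BnBr (1.0 equiv), K2CO3 (1.0 equiv), acetone, rt, argon
Reagents that add atoms: benzyl bromide, BrCc1ccccc1
Why: Williamson ether synthesis with one equivalent of halide and a weak base should alkylate the C4 hydroxyl, which is the more acidic one (meta to both methoxy groups) and sterically open, whereas the C1 hydroxyl is shielded and hydrogen-bonded by its two ortho methoxy groups.

Step 3
Reactants: 4 1-fluoro-3,5-dimethoxybenzene
Product: 6 2-fluoro-4,6-dimethoxybenzaldehyde, via aryl iminium chloride 5 (not isolated)
Conditions: POCl3, DMF, 0 °C to 70 °C; then ice-water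
Reagents that add atoms: N,N-dimethylformamide, CN(C)C=O; water, O
Why: Vilsmeier–Haack formylation is an electrophilic aromatic substitution that should favour the carbon next to fluorine (ortho to one methoxy group, para to the other, and less crowded than the carbon between the two methoxy groups); the minor 4-fluoro-2,6-dimethoxy isomer is removed by chromatography.

Step 4
Reactants: 3 4-(benzyloxy)-2,6-dimethoxyphenol; 6 2-fluoro-4,6-dimethoxybenzaldehyde
Product: 7 2-[4-(benzyloxy)-2,6-dimethoxyphenoxy]-4,6-dimethoxybenzaldehyde
Conditions: Cs2CO3, DMSO, 110 °C, argon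
Reagents that add atoms: none
Why: Nucleophilic aromatic substitution by addition–elimination, in which the ortho formyl group stabilises the anionic adduct, fluoride is the best leaving group for this mechanism, both methoxy groups are meta to the attacked carbon and so do not deactivate it, and the caesium phenoxide in DMSO is reactive enough despite its two ortho substituents.

Step 5
Reactants: 7 2-[4-(benzyloxy)-2,6-dimethoxyphenoxy]-4,6-dimethoxybenzaldehyde
Product: 9 2-[4-(benzyloxy)-2,6-dimethoxyphenoxy]-4,6-dimethoxyphenol, via aryl formate 8 (not isolated)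
Conditions: mCPBA, CH2Cl2, 0 °C to rt; wash with aq. NaHCO3; then K2CO3 (0.2 equiv), MeOH, rt
Reagents that add atoms: mCPBA (3-chloroperoxybenzoic acid), OOC(=O)c1cccc(Cl)c1
Why: Baeyer–Villiger oxidation of an aldehyde on a trioxygenated ring proceeds with migration of the electron-rich aryl group to give the aryl formate, which methanol transesterifies, so the carbon that activated the fluoride displacement becomes the ring B hydroxyl needed for the second ether.

Step 6
Reactants: 9 2-[4-(benzyloxy)-2,6-dimethoxyphenoxy]-4,6-dimethoxyphenol; 10 1-iodo-3,5-dimethoxybenzene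
Product: 11 5-(benzyloxy)-2-[2-(3,5-dimethoxyphenoxy)-3,5-dimethoxyphenoxy]-1,3-dimethoxybenzene
Conditions: CuI (10 mol%), picolinic acid (20 mol%), K3PO4, DMSO, 90 °C, argon
Reagents that add atoms: none
Why: Ullmann-type copper-catalysed diaryl ether coupling with picolinic acid as ligand is suited to ortho,ortho-disubstituted electron-rich phenols and aryl iodides, and the benzyl and methyl ethers are inert under these conditions.

Step 7
Reactants: 11 5-(benzyloxy)-2-[2-(3,5-dimethoxyphenoxy)-3,5-dimethoxyphenoxy]-1,3-dimethoxybenzene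
Product: 12 4-[2-(3,5-dimethoxyphenoxy)-3,5-dimethoxyphenoxy]-3,5-dimethoxyphenol
Conditions: H2 (1 atm), Pd/C (palladium metal on carbon), EtOAc/MeOH, rt
Reagents that add atoms: none
Why: Catalytic hydrogenolysis cleaves only the benzylic carbon–oxygen bond and spares diaryl and methyl aryl ethers, which frees the single hydroxyl at C4 of ring C.

Step 8
Reactants: 13 1,3,5-trimethoxybenzene
Product: 14 2,4,6-trimethoxyphenyllead triacetate
Conditions: Pb(OAc)4, AcOH, CHCl3, rt, dark
Reagents that add atoms: lead tetraacetate Pb(OAc)4, CC(=O)O[Pb](OC(C)=O)(OC(C)=O)OC(C)=O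
Why: Direct plumbation is an electrophilic aromatic substitution by Pb(OAc)4 (tetravalent lead) that is known for strongly activated arenes, and the threefold symmetry of 13 allows only one monoplumbated product.

Step 9
Reactants: 12 4-[2-(3,5-dimethoxyphenoxy)-3,5-dimethoxyphenoxy]-3,5-dimethoxyphenol; 14 2,4,6-trimethoxyphenyllead triacetate (2.3 equiv)
Product: 16 4-[2-(3,5-dimethoxyphenoxy)-3,5-dimethoxyphenoxy]-3,5-dimethoxy-2,6-bis(2,4,6-trimethoxyphenyl)phenol, via monoarylated phenol 15 (not isolated)
Conditions: pyridine, CHCl3, 40 to 60 °C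
Reagents that add atoms: none
Why: Pyridine-assisted exchange of one acetate of 14 for the phenoxide oxygen of 12 places both partners on the same tetravalent lead centre; the aryl group then moves from lead to the ortho carbon of the phenoxide (ligand coupling), lead departs as Pb(OAc)2 (divalent lead), and the resulting 6-aryl-cyclohexa-2,4-dienone enolises to phenol 15, which goes through the same cycle at its other ortho carbon. The closest known reaction type is the Pinhey ortho C-arylation of electron-rich phenols of the 3,4,5-trimethoxyphenol class with aryllead triacetates, which is known to transfer 2,4,6-trimethoxyphenyl groups and to give 2,6-diarylphenols with excess reagent. No ring is closed and no stereocentre is formed. The step requires arylation only at C3 and C5 of ring C: the sole hydroxyl able to bind lead lies between these two carbons, its para carbon is blocked by the ether oxygen to ring B, and rings A and B carry only ethers. Because the carbon–carbon bond forms inside the coordination sphere of lead by way of a dienone, the four ortho oxygen substituents around each new bond should be tolerated, and neither a halogenated ring C nor a labile 2,6-dioxygenated arylboronic acid is needed. A third transfer is held back by the small excess of 14 and by the crowding of the 2,6-diarylphenol.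

Step 10
Reactants: 16 4-[2-(3,5-dimethoxyphenoxy)-3,5-dimethoxyphenoxy]-3,5-dimethoxy-2,6-bis(2,4,6-trimethoxyphenyl)phenol
Product: 17 CNP0228669.0, 4-[2-(3,5-dihydroxyphenoxy)-3,5-dihydroxyphenoxy]-2,6-bis(2,4,6-trihydroxyphenyl)benzene-1,3,5-triol
Conditions: BBr3 (excess), CH2Cl2, −78 °C to rt; then degassed H2O, argon
Reagents that add atoms: none
Why: Lewis acid-mediated ether cleavage with BBr3 attacks only the methyl carbons of the twelve aryl methyl ethers, so the two diaryl ether bonds and the two biaryl bonds stay intact, and the aqueous (not methanolic) quench avoids acid-catalysed re-etherification of the phloroglucinol rings.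

**Compound list**

1 | 2,6-dimethoxy-1,4-benzoquinone | COC1=CC(=O)C=C(OC)C1=O | starting material
2 | 2,6-dimethoxybenzene-1,4-diol | COc1cc(O)cc(OC)c1O | intermediate
3 | 4-(benzyloxy)-2,6-dimethoxyphenol | COc1cc(OCc2ccccc2)cc(OC)c1O | intermediate
4 | 1-fluoro-3,5-dimethoxybenzene | COc1cc(F)cc(OC)c1 | starting material
5 | N-[(2-fluoro-4,6-dimethoxyphenyl)methylidene]-N-methylmethanaminium chloride (formed in the flask) | COc1cc(F)c(C=[N+](C)C)c(OC)c1.[Cl-] | intermediate
6 | 2-fluoro-4,6-dimethoxybenzaldehyde | COc1cc(F)c(C=O)c(OC)c1 | intermediate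
7 | 2-[4-(benzyloxy)-2,6-dimethoxyphenoxy]-4,6-dimethoxybenzaldehyde | COc1cc(OC)c(C=O)c(Oc2c(OC)cc(OCc3ccccc3)cc2OC)c1 | intermediate
8 | 2-[4-(benzyloxy)-2,6-dimethoxyphenoxy]-4,6-dimethoxyphenyl formate (formed in the flask) | COc1cc(OC)c(OC=O)c(Oc2c(OC)cc(OCc3ccccc3)cc2OC)c1 | intermediate
9 | 2-[4-(benzyloxy)-2,6-dimethoxyphenoxy]-4,6-dimethoxyphenol | COc1cc(OC)c(O)c(Oc2c(OC)cc(OCc3ccccc3)cc2OC)c1 | intermediate
10 | 1-iodo-3,5-dimethoxybenzene | COc1cc(I)cc(OC)c1 | starting material
11 | 5-(benzyloxy)-2-[2-(3,5-dimethoxyphenoxy)-3,5-dimethoxyphenoxy]-1,3-dimethoxybenzene | COc1cc(OC)cc(Oc2c(OC)cc(OC)cc2Oc2c(OC)cc(OCc3ccccc3)cc2OC)c1 | intermediate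
12 | 4-[2-(3,5-dimethoxyphenoxy)-3,5-dimethoxyphenoxy]-3,5-dimethoxyphenol | COc1cc(OC)cc(Oc2c(OC)cc(OC)cc2Oc2c(OC)cc(O)cc2OC)c1 | intermediate
13 | 1,3,5-trimethoxybenzene | COc1cc(OC)cc(OC)c1 | starting material
14 | 2,4,6-trimethoxyphenyllead triacetate | COc1cc(OC)c([Pb](OC(C)=O)(OC(C)=O)OC(C)=O)c(OC)c1 | intermediate
15 | 4-[2-(3,5-dimethoxyphenoxy)-3,5-dimethoxyphenoxy]-3,5-dimethoxy-2-(2,4,6-trimethoxyphenyl)phenol (formed in the flask) | COc1cc(OC)cc(Oc2c(OC)cc(OC)cc2Oc2c(OC)cc(O)c(-c3c(OC)cc(OC)cc3OC)c2OC)c1 | intermediate
16 | 4-[2-(3,5-dimethoxyphenoxy)-3,5-dimethoxyphenoxy]-3,5-dimethoxy-2,6-bis(2,4,6-trimethoxyphenyl)phenol | COc1cc(OC)cc(Oc2c(OC)cc(OC)cc2Oc2c(OC)c(-c3c(OC)cc(OC)cc3OC)c(O)c(-c3c(OC)cc(OC)cc3OC)c2OC)c1 | intermediate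
17 | CNP0228669.0, 4-[2-(3,5-dihydroxyphenoxy)-3,5-dihydroxyphenoxy]-2,6-bis(2,4,6-trihydroxyphenyl)benzene-1,3,5-triol | Oc1cc(O)cc(Oc2c(O)cc(O)cc2Oc2c(O)c(-c3c(O)cc(O)cc3O)c(O)c(-c3c(O)cc(O)cc3O)c2O)c1 | target

**Summary**

Total step count: 10.
Longest linear sequence: 8 steps (steps 1, 2, 4, 5, 6, 7, 9 and 10, from quinone 1).

**Steps most likely to fail**

Step 9. The second aryl transfer may stall at the crowded monoarylated stage, or the very electron-rich phenol may be oxidised by tetravalent lead in competition with ligand coupling. The fallback forms the same two biaryl bonds by cross-coupling. Setting out from 12, iodination of both carbons ortho to the hydroxyl with I2 and NaHCO3 in aqueous THF at 0 °C should give 4-[2-(3,5-dimethoxyphenoxy)-3,5-dimethoxyphenoxy]-2,6-diiodo-3,5-dimethoxyphenol F1, since only the phenolate ring is nucleophilic enough for molecular iodine. O-Methylation with MeI and K2CO3 in DMF should give 1-[2-(3,5-dimethoxyphenoxy)-3,5-dimethoxyphenoxy]-3,5-diiodo-2,4,6-trimethoxybenzene F2. Twofold Suzuki–Miyaura coupling with (2,4,6-trimethoxyphenyl)boronic acid under Pd(OAc)2 and 2-dicyclohexylphosphino-2',6'-dimethoxybiphenyl with K3PO4 in toluene/H2O at 100 °C should give 1-[2-(3,5-dimethoxyphenoxy)-3,5-dimethoxyphenoxy]-2,4,6-trimethoxy-3,5-bis(2,4,6-trimethoxyphenyl)benzene F3. BBr3 under the conditions of step 10 then cleaves thirteen methyl ethers, and the route is rejoined at 17.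

Step 6. The tetraoxygenated phenoxide may degrade oxidatively at copper, and carbon–oxygen bond formation may be slow at an oxygen flanked by a methoxy group and a bulky aryloxy group. The fallback is a metal-free O-arylation with a diaryliodonium salt of trivalent iodine. Setting out from 10, oxidation with mCPBA and TsOH·H2O in MeCN followed by addition of 13 should give (3,5-dimethoxyphenyl)(2,4,6-trimethoxyphenyl)iodonium 4-methylbenzenesulfonate F4, in which the trimethoxyphenyl group is the ligand that is not transferred. Treatment of 9 with KOt-Bu and this salt in THF at rt to 40 °C should transfer the 3,5-dimethoxyphenyl group to oxygen, which returns to the route at 11.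

Step 10. Cleavage may stop short at some of the twelve methyl ethers, and the free polyphenol may oxidise in air during purification, giving mixtures that are hard to separate. The fallback is capture and release. Setting out from 16, the crude product of the BBr3 reaction is acetylated at once with Ac2O and pyridine to 4-[2-(3,5-diacetoxyphenoxy)-3,5-diacetoxyphenoxy]-2,6-bis(2,4,6-triacetoxyphenyl)benzene-1,3,5-triyl triacetate F5. This is stable to air and silica and can be freed from partly methylated material by chromatography. Deacetylation with catalytic K2CO3 in degassed MeOH under argon, neutralised with an acidic ion-exchange resin, comes back to the route at 17.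

Further compounds
F1 | step 9 | 4-[2-(3,5-dimethoxyphenoxy)-3,5-dimethoxyphenoxy]-2,6-diiodo-3,5-dimethoxyphenol | COc1cc(OC)cc(Oc2c(OC)cc(OC)cc2Oc2c(OC)c(I)c(O)c(I)c2OC)c1
F2 | step 9 | 1-[2-(3,5-dimethoxyphenoxy)-3,5-dimethoxyphenoxy]-3,5-diiodo-2,4,6-trimethoxybenzene | COc1cc(OC)cc(Oc2c(OC)cc(OC)cc2Oc2c(OC)c(I)c(OC)c(I)c2OC)c1
F3 | step 9 | 1-[2-(3,5-dimethoxyphenoxy)-3,5-dimethoxyphenoxy]-2,4,6-trimethoxy-3,5-bis(2,4,6-trimethoxyphenyl)benzene | COc1cc(OC)cc(Oc2c(OC)cc(OC)cc2Oc2c(OC)c(-c3c(OC)cc(OC)cc3OC)c(OC)c(-c3c(OC)cc(OC)cc3OC)c2OC)c1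
F4 | step 6 | (3,5-dimethoxyphenyl)(2,4,6-trimethoxyphenyl)iodonium 4-methylbenzenesulfonate | COc1cc(OC)cc([I+]c2c(OC)cc(OC)cc2OC)c1.Cc1ccc(S(=O)(=O)[O-])cc1
F5 | step 10 | 4-[2-(3,5-diacetoxyphenoxy)-3,5-diacetoxyphenoxy]-2,6-bis(2,4,6-triacetoxyphenyl)benzene-1,3,5-triyl triacetate | CC(=O)Oc1cc(OC(C)=O)cc(Oc2c(OC(C)=O)cc(OC(C)=O)cc2Oc2c(OC(C)=O)c(-c3c(OC(C)=O)cc(OC(C)=O)cc3OC(C)=O)c(OC(C)=O)c(-c3c(OC(C)=O)cc(OC(C)=O)cc3OC(C)=O)c2OC(C)=O)c1
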